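The dimer is cut at the C4–C6 interflavan bond into two copies of one benzyl-protected 2,3-cis flavan-3-ol, and the pyran ring C of that monomer is cut at C2–C3. Because C2 carries both O1 and ring B, the C2–C3 bond can be made as the C=C of a cyclic aryl enol ether: ring-closing metathesis of an O-(1-arylvinyl) ortho-allylphenol closes ring C as a flav-2-ene in one operation. Hydroboration, oxidation and a dynamic kinetic hydrogenation then set C2 and C3. C4 oxygenation, thiolysis and silver-promoted coupling of the 4-thioether with the 3,4-diol join the halves before global hydrogenolysis.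

Key step: step 7

Remark: the sense of enantioinduction in step 10 is assigned by analogy with 2-arylcyclohexanones; if the first run shows the opposite sense, the mirror-image catalyst is used.

Step 1
Reactants: 1 2,3-dihydroxybenzaldehyde
Product: 2 2,3-bis(benzyloxy)benzaldehyde
Conditions: BnBr (2.4 equiv), K2CO3, DMF, 60 °C
Reagents that add atoms: benzyl bromide, BrCc1ccccc1
Why: Williamson O-benzylation of both phenols should proceed cleanly, since the aldehyde is inert to K2CO3 and BnBr.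

Step 2
Reactants: 2 2,3-bis(benzyloxy)benzaldehyde
Product: 4 2,3-bis(benzyloxy)phenol, via aryl formate 3 (not isolated)
Conditions: mCPBA, CH2Cl2, rt; then K2CO3 (cat.), MeOH, rt
Reagents that add atoms: mCPBA (3-chloroperbenzoic acid), OOC(=O)c1cccc(Cl)c1
Why: Dakin-type Baeyer–Villiger oxidation, in which the electron-rich aryl group migrates in preference to hydride to give the formate, which methanolysis cleaves to the phenol.

Step 3
Reactants: 4 2,3-bis(benzyloxy)phenol
Product: 5 1-(allyloxy)-2,3-bis(benzyloxy)benzene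
Conditions: allyl bromide, K2CO3, acetone, reflux
Reagents that add atoms: allyl bromide, C=CCBr
Why: Williamson O-allylation of the only free phenol.

Step 4
Reactants: 5 1-(allyloxy)-2,3-bis(benzyloxy)benzene
Product: 7 6-allyl-2,3-bis(benzyloxy)phenol, via ortho-dienone 6 (not isolated)
Conditions: PhNEt2, 190 °C, Ar
Reagents that add atoms: none
Why: Aromatic Claisen [3,3]-rearrangement should deliver the allyl group to C6, the only free ortho position, and the dienone tautomerizes to the phenol; benzyl aryl ethers tolerate the temperature.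

Step 5
Reactants: 7 6-allyl-2,3-bis(benzyloxy)phenol; 8 3,4-bis(benzyloxy)benzoic acid
Product: 9 6-allyl-2,3-bis(benzyloxy)phenyl 3,4-bis(benzyloxy)benzoate
Conditions: DCC, DMAP (cat.), CH2Cl2, rt
Reagents that add atoms: none
Why: Steglich esterification, in which acyl transfer through the acylpyridinium ion should overcome the hindrance of the 2,6-disubstituted phenol.

Step 6
Reactants: 9 6-allyl-2,3-bis(benzyloxy)phenyl 3,4-bis(benzyloxy)benzoate
Product: 10 1-allyl-3,4-bis(benzyloxy)-2-({1-[3,4-bis(benzyloxy)phenyl]ethenyl}oxy)benzene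
Conditions: Tebbe reagent Cp2Ti(μ-CH2)(μ-Cl)AlMe2 (1.3 equiv), pyridine (cat.), THF/PhMe, −40 → 0 °C; filtration through basic alumina
Reagents that add atoms: Tebbe reagent, C[Al-]1(C)C[Ti](C2C=CC=C2)(C2C=CC=C2)[Cl+]1
Why: Tebbe methylenation of an aryl benzoate to the 1-aryloxy-1-arylethene; at low temperature the titanium methylidene should react with the ester carbonyl faster than with the monosubstituted alkene.

Step 7
Reactants: 10 1-allyl-3,4-bis(benzyloxy)-2-({1-[3,4-bis(benzyloxy)phenyl]ethenyl}oxy)benzene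
Product: 11 7,8-bis(benzyloxy)-2-[3,4-bis(benzyloxy)phenyl]-4H-chromene
Conditions: second-generation Grubbs catalyst (H2IMes)(PCy3)Cl2Ru=CHPh (5 mol %), 1,4-benzoquinone (10 mol %), PhMe, 80 °C, Ar sparge
Reagents that add atoms: none
Why: The ruthenium alkylidene should load on the monosubstituted allyl olefin, add [2+2] to the 1,1-disubstituted enol ether, and the ruthenacyclobutane should collapse with loss of ethene to form the C2=C3 bond. The closest known reaction type is ring-closing metathesis of olefinic enol ethers made by ester methylenation, which gives 2-substituted benzofurans, 4H-chromenes and dihydropyrans. Ring C is closed as an unstrained six-membered ring by intramolecular metathesis between the allyl terminus (C3) and the enol ether carbon (C2), with the cis-alkene inside the ring and the gaseous by-product driving the equilibrium. No stereocenter is formed: 11 is achiral, and C2 and C3 are set afterwards by the syn hydroboration of step 8 and the hydrogenation of step 10. The step needs initiation at the allyl group and not at the enol ether, and no allyl-to-propenyl isomerization (which would lead to a benzofuran); the 1,1-disubstitution of the enol ether blocks carbene formation there, and 1,4-benzoquinone traps ruthenium hydrides.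

Step 8
Reactants: 11 7,8-bis(benzyloxy)-2-[3,4-bis(benzyloxy)phenyl]-4H-chromene
Product: 13 rac-(2R*,3S*)-7,8-bis(benzyloxy)-2-[3,4-bis(benzyloxy)phenyl]chroman-3-ol, via trans-alkylborane 12 (not isolated)
Conditions: BH3·THF, THF, 0 °C → rt; then NaOH (3 M), H2O2 (30 %), 0 °C
Reagents that add atoms: borane–tetrahydrofuran, B.C1CCOC1 (boron stays in 12 only); hydrogen peroxide, OO
Why: Brown hydroboration–oxidation: boron should add to C3, the β-carbon of the enol ether, and hydrogen to C2 on the same face, so oxidation with retention gives only the racemic 2,3-trans alcohol.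

Step 9
Reactants: 13 rac-(2R*,3S*)-7,8-bis(benzyloxy)-2-[3,4-bis(benzyloxy)phenyl]chroman-3-ol
Product: 14 rac-7,8-bis(benzyloxy)-2-[3,4-bis(benzyloxy)phenyl]chroman-3-one
Conditions: Dess–Martin periodinane, CH2Cl2, rt
Reagents that add atoms: none
Why: Dess–Martin oxidation of the secondary alcohol should give the flavan-3-one, which removes the C3 center and makes C2 epimerizable.

Step 10
Reactants: 14 rac-7,8-bis(benzyloxy)-2-[3,4-bis(benzyloxy)phenyl]chroman-3-one
Product: 15 (2R,3R)-7,8-bis(benzyloxy)-2-[3,4-bis(benzyloxy)phenyl]chroman-3-ol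
Conditions: H2 (20 atm), RuCl2[(S)-xylbinap][(S)-daipen] (1 mol %), KOtBu (20 mol %), iPrOH/THF, 25 °C
Reagents that add atoms: none
Why: Ruthenium diphosphine/diamine hydrogenation with dynamic kinetic resolution: KOtBu should racemize C2 through the enolate while the chiral catalyst reduces the (2R)-ketone faster, and hydride delivery to the face opposite the 2-aryl group sets C3 as R and gives the 2,3-cis alcohol.

Step 11
Reactants: 15 (2R,3R)-7,8-bis(benzyloxy)-2-[3,4-bis(benzyloxy)phenyl]chroman-3-ol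
Product: 16 (2R,3R,4S)-7,8-bis(benzyloxy)-2-[3,4-bis(benzyloxy)phenyl]chroman-3,4-diol
Conditions: DDQ (1.5 equiv), CH2Cl2/H2O (20:1), rt
Reagents that add atoms: water, O
Why: Benzylic oxidation by hydride abstraction: DDQ should remove hydride from C4 (para to the 7-benzyloxy group, ortho to O1), and water adds to the quinone-methide-type cation anti to the axial 3-hydroxyl, which sets the 3,4-trans (4S) alcohol.

Step 12
Reactants: 16 (2R,3R,4S)-7,8-bis(benzyloxy)-2-[3,4-bis(benzyloxy)phenyl]chroman-3,4-diol (one part of the material)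
Product: 17 (2R,3S,4S)-4-(benzylsulfanyl)-7,8-bis(benzyloxy)-2-[3,4-bis(benzyloxy)phenyl]chroman-3-ol
Conditions: BnSH (5 equiv), camphorsulfonic acid (10 mol %), CH2Cl2, 0 °C → rt
Reagents that add atoms: phenylmethanethiol, SCc1ccccc1
Why: Acid-catalysed thiolysis (SN1): the C4 cation should be regenerated from the benzylic alcohol and captured by the excess thiol anti to the 3-hydroxyl, faster than by any arene.

Step 13
Reactants: 17 (2R,3S,4S)-4-(benzylsulfanyl)-7,8-bis(benzyloxy)-2-[3,4-bis(benzyloxy)phenyl]chroman-3-ol; 16 (2R,3R,4S)-7,8-bis(benzyloxy)-2-[3,4-bis(benzyloxy)phenyl]chroman-3,4-diol (4 equiv, excess recovered)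
Product: 18 octa-O-benzyl ether of 19 (upper unit 2,3-cis-3,4-trans, joined C4→C6 to the lower 2,3-cis-3,4-trans 3,4-diol unit)
Conditions: AgBF4 (2.5 equiv), THF, 0 °C, dark; aq NaHCO3
Reagents that add atoms: none
Why: Thiophilic activation and Friedel–Crafts arylation: the soft silver ion should remove the benzylthiolate of 17 without activating the C4 hydroxyl of 16, and the cation is attacked by C6 of 16 (para to O1, ortho to the 7-benzyloxy group) from the face anti to the 3-hydroxyl, which sets the upper C4 center 3,4-trans.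

Step 14
Reactants: 18 octa-O-benzyl ether of 19
Product: 19 (2R,3R,4S)-2-(3,4-dihydroxyphenyl)-6-[(2R,3R,4S)-2-(3,4-dihydroxyphenyl)-3,7,8-trihydroxychroman-4-yl]chroman-3,4,7,8-tetrol
Conditions: H2 (1 atm), Pd(OH)2/C, THF/MeOH/H2O, rt, monitored and stopped at full debenzylation
Reagents that add atoms: none
Why: Hydrogenolysis of the eight benzyl aryl ethers, which should be cleaved much faster under neutral conditions than the secondary benzylic C4–OH bond, the ring C–O bonds and the interflavan C–C bond.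

Compound list
1 | 2,3-dihydroxybenzaldehyde | O=Cc1cccc(O)c1O | starting material
2 | 2,3-bis(benzyloxy)benzaldehyde | O=Cc1cccc(OCc2ccccc2)c1OCc1ccccc1 | intermediate
3 | 2,3-bis(benzyloxy)phenyl formate (not isolated) | O=COc1cccc(OCc2ccccc2)c1OCc1ccccc1 | intermediate
4 | 2,3-bis(benzyloxy)phenol | Oc1cccc(OCc2ccccc2)c1OCc1ccccc1 | intermediate
5 | 1-(allyloxy)-2,3-bis(benzyloxy)benzene | C=CCOc1cccc(OCc2ccccc2)c1OCc1ccccc1 | intermediate
6 | 6-allyl-2,3-bis(benzyloxy)cyclohexa-2,4-dien-1-one (not isolated) | C=CCC1C=CC(OCc2ccccc2)=C(OCc2ccccc2)C1=O | intermediate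
7 | 6-allyl-2,3-bis(benzyloxy)phenol | C=CCc1ccc(OCc2ccccc2)c(OCc2ccccc2)c1O | intermediate
8 | 3,4-bis(benzyloxy)benzoic acid | OC(=O)c1ccc(OCc2ccccc2)c(OCc2ccccc2)c1 | starting material
9 | 6-allyl-2,3-bis(benzyloxy)phenyl 3,4-bis(benzyloxy)benzoate | C=CCc1ccc(OCc2ccccc2)c(OCc2ccccc2)c1OC(=O)c1ccc(OCc2ccccc2)c(OCc2ccccc2)c1 | intermediate
10 | 1-allyl-3,4-bis(benzyloxy)-2-({1-[3,4-bis(benzyloxy)phenyl]ethenyl}oxy)benzene | C=CCc1ccc(OCc2ccccc2)c(OCc2ccccc2)c1OC(=C)c1ccc(OCc2ccccc2)c(OCc2ccccc2)c1 | intermediate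
11 | 7,8-bis(benzyloxy)-2-[3,4-bis(benzyloxy)phenyl]-4H-chromene (flav-2-ene, achiral) | C1=C(c2ccc(OCc3ccccc3)c(OCc3ccccc3)c2)Oc2c(C1)ccc(OCc1ccccc1)c2OCc1ccccc1 | intermediate
12 | rac-(2,3-trans)-[7,8-bis(benzyloxy)-2-(3,4-bis(benzyloxy)phenyl)chroman-3-yl]borane (racemate, one enantiomer drawn; not isolated) | O(Cc1ccccc1)c1ccc([C@H]2Oc3c(ccc(OCc4ccccc4)c3OCc3ccccc3)C[C@@H]2B)cc1OCc1ccccc1 | intermediate
13 | rac-(2R*,3S*)-7,8-bis(benzyloxy)-2-[3,4-bis(benzyloxy)phenyl]chroman-3-ol (2,3-trans; racemate, the 2R,3S enantiomer drawn) | O(Cc1ccccc1)c1ccc([C@H]2Oc3c(ccc(OCc4ccccc4)c3OCc3ccccc3)C[C@@H]2O)cc1OCc1ccccc1 | intermediate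
14 | rac-7,8-bis(benzyloxy)-2-[3,4-bis(benzyloxy)phenyl]chroman-3-one (racemic at C2) | O=C1Cc2ccc(OCc3ccccc3)c(OCc3ccccc3)c2OC1c1ccc(OCc2ccccc2)c(OCc2ccccc2)c1 | intermediate
15 | (2R,3R)-7,8-bis(benzyloxy)-2-[3,4-bis(benzyloxy)phenyl]chroman-3-ol (2,3-cis) | O(Cc1ccccc1)c1ccc([C@H]2Oc3c(ccc(OCc4ccccc4)c3OCc3ccccc3)C[C@H]2O)cc1OCc1ccccc1 | intermediate
16 | (2R,3R,4S)-7,8-bis(benzyloxy)-2-[3,4-bis(benzyloxy)phenyl]chroman-3,4-diol (2,3-cis-3,4-trans) | c1cc2c(c(OCc3ccccc3)c1OCc1ccccc1)O[C@H](c1ccc(OCc3ccccc3)c(OCc3ccccc3)c1)[C@H](O)[C@H]2O | intermediate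
17 | (2R,3S,4S)-4-(benzylsulfanyl)-7,8-bis(benzyloxy)-2-[3,4-bis(benzyloxy)phenyl]chroman-3-ol (2,3-cis-3,4-trans) | c1cc2c(c(OCc3ccccc3)c1OCc1ccccc1)O[C@H](c1ccc(OCc3ccccc3)c(OCc3ccccc3)c1)[C@H](O)[C@H]2SCc1ccccc1 | intermediate
18 | octa-O-benzyl ether of 19: all eight phenols as benzyl ethers, the three secondary hydroxyls free, spatial arrangement as in 19 | O(Cc5ccccc5)c1ccc([C@H]2Oc3c(ccc(OCc5ccccc5)c3OCc5ccccc5)[C@H](c3cc4c(c(OCc5ccccc5)c3OCc5ccccc5)O[C@H](c3ccc(OCc5ccccc5)c(OCc5ccccc5)c3)[C@H](O)[C@H]4O)[C@H]2O)cc1OCc1ccccc1 | intermediate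
19 | (2R,3R,4S)-2-(3,4-dihydroxyphenyl)-6-[(2R,3R,4S)-2-(3,4-dihydroxyphenyl)-3,7,8-trihydroxychroman-4-yl]chroman-3,4,7,8-tetrol | Oc1ccc([C@H]2Oc3c(ccc(O)c3O)[C@H](c3cc4c(c(O)c3O)O[C@H](c3ccc(O)c(O)c3)[C@H](O)[C@H]4O)[C@H]2O)cc1O | target

Total step count: 14. Longest linear sequence: 14 steps (1 → 19; compound 16 enters step 13 twice, once as such and once as 17).

Steps most likely to fail

Step 13. The free 3- and 4-hydroxyls of 16 may be alkylated in competition with C6, and the HBF4 that builds up may ionize the C4–OH of 16 itself, leading to ether-linked and oligomeric products. The fallback sets out from 16 and comes back at 18. Acetylation of 16 (Ac2O, pyridine, DMAP) should give the 3,4-di-O-acetate of 16 F3, which has no free hydroxyl and a C4 ester that the silver ion does not activate. Coupling of 17 with F3 (AgBF4, THF, 0 °C) should give the lower-unit 3,4-di-O-acetate of 18 F4, and methanolysis (K2CO3, MeOH/THF) returns 18.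

Step 10. Epimerization at C2 may be slow relative to reduction, or enantioface discrimination may be poor on a ketone that is not conjugated to an arene, so that a mixture of stereoisomers results. The fallback sets out from 11 and comes back at 15. Asymmetric hydroboration of 11 with monoisopinocampheylborane (from the α-pinene enantiomer that gives the 2R,3S product), then NaOH/H2O2, should give the trans alcohol as a single enantiomer, (2R,3S)-7,8-bis(benzyloxy)-2-[3,4-bis(benzyloxy)phenyl]chroman-3-ol F1. Dess–Martin oxidation should give (2R)-7,8-bis(benzyloxy)-2-[3,4-bis(benzyloxy)phenyl]chroman-3-one F2, and reduction with LiBH(s-Bu)3 in THF at −78 °C, hydride anti to the 2-aryl group, returns 15.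

Step 14. Over-reduction may occur: the benzylic C4–OH bond of the lower unit may be hydrogenolysed while the benzyl ethers are removed. The fallback sets out from 18 and comes back at 19. Silylation of the three secondary hydroxyls (TBSOTf, 2,6-lutidine, CH2Cl2, −78 °C) should give the tris-TBS ether of 18 F5, whose bulky benzylic silyl ether resists hydrogenolysis. Hydrogenolysis (H2, Pd(OH)2/C, EtOAc) should give the tris-TBS ether of 19 F6, and desilylation with TBAF buffered with AcOH in THF at 0 °C gives 19.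

Further compounds
F1 | step 10 | (2R,3S)-7,8-bis(benzyloxy)-2-[3,4-bis(benzyloxy)phenyl]chroman-3-ol (single enantiomer of 13) | O(Cc1ccccc1)c1ccc([C@H]2Oc3c(ccc(OCc4ccccc4)c3OCc3ccccc3)C[C@@H]2O)cc1OCc1ccccc1
F2 | step 10 | (2R)-7,8-bis(benzyloxy)-2-[3,4-bis(benzyloxy)phenyl]chroman-3-one | O(Cc1ccccc1)c1ccc([C@H]2Oc3c(ccc(OCc4ccccc4)c3OCc3ccccc3)CC2=O)cc1OCc1ccccc1
F3 | step 13 | 3,4-di-O-acetate of 16 | c1cc2c(c(OCc3ccccc3)c1OCc1ccccc1)O[C@H](c1ccc(OCc3ccccc3)c(OCc3ccccc3)c1)[C@H](OC(C)=O)[C@H]2OC(C)=O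
F4 | step 13 | lower-unit 3,4-di-O-acetate of 18 | O(Cc5ccccc5)c1ccc([C@H]2Oc3c(ccc(OCc5ccccc5)c3OCc5ccccc5)[C@H](c3cc4c(c(OCc5ccccc5)c3OCc5ccccc5)O[C@H](c3ccc(OCc5ccccc5)c(OCc5ccccc5)c3)[C@H](OC(C)=O)[C@H]4OC(C)=O)[C@H]2O)cc1OCc1ccccc1
F5 | step 14 | tris-O-(tert-butyldimethylsilyl) ether of 18 | O(Cc5ccccc5)c1ccc([C@H]2Oc3c(ccc(OCc5ccccc5)c3OCc5ccccc5)[C@H](c3cc4c(c(OCc5ccccc5)c3OCc5ccccc5)O[C@H](c3ccc(OCc5ccccc5)c(OCc5ccccc5)c3)[C@H](O[Si](C)(C)C(C)(C)C)[C@H]4O[Si](C)(C)C(C)(C)C)[C@H]2O[Si](C)(C)C(C)(C)C)cc1OCc1ccccc1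
F6 | step 14 | tris-O-(tert-butyldimethylsilyl) ether of 19 (all phenols free) | Oc1ccc([C@H]2Oc3c(ccc(O)c3O)[C@H](c3cc4c(c(O)c3O)O[C@H](c3ccc(O)c(O)c3)[C@H](O[Si](C)(C)C(C)(C)C)[C@H]4O[Si](C)(C)C(C)(C)C)[C@H]2O[Si](C)(C)C(C)(C)C)cc1O
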